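Each quinone ring is numbered C1 (C=O), C2 (OH), C3 (CH3), C4 (C=O), C5 (inter-ring carbon), C6 (phenethyl carbon); rings A and B are identical. The route exploits the fact that the congested C5–C5' bond is flanked by the carbonyl carbons C4 and C4', so C4–C5–C5'–C4' is a latent succinate. That bond is made early between sp3 carbons. One alkoxide treatment then forms C3–C4 and C3'–C4' and closes both carbocycles as 2-methylcyclohexane-1,3-diones. The precursor is an open-chain dimethyl succinate bearing a 1-(2-methoxyphenyl)-5-oxoheptan-3-yl arm on each central carbon. Dehydrogenation and oxidation at C1 finish the synthesis.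

Key step: step 6

Assumption: the target string carries no stereodescriptor. The tetra-ortho-substituted C5–C5' axis may be configurationally stable, and the route delivers the racemate.

Remarks on the design:
- **Atom mapping of 10.** Ester carbon = C4, succinate CH = C5, branched CH = C6, chain CH2 = C1, ketone carbon = C2, ethyl CH2 = C3, ethyl CH3 = ring methyl. After aromatisation the only free ring position is C1, para to the C4 hydroxyl, so the oxygen pattern of the target follows. The connectivity of 10 and 13 needs no change.
- **Acetate unit.** It is introduced by a Lewis-acid Mukaiyama–Michael addition rather than by malonate addition and decarboxylation. This saves one step and avoids an alkoxide medium that could cyclise the adduct prematurely.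
- **Extra competitor in the key step.** In 10 the C1 enolate can reach the remote ester C4' through a five-membered transition state. Methyl esters are therefore kept and matched with NaOMe, so the closure runs under thermodynamic control.
- **Furan hazard.** 13 contains the 1,4-dicarbonyl array C4–C5–C5'–C4'. Strong acid and very high temperature are avoided from step 6 on to suppress Paal–Knorr furan formation.

Step 1
Reactants: 1 3-(2-methoxyphenyl)propanal; 2 diethyl (2-oxobutyl)phosphonate
Product: 3 (E)-7-(2-methoxyphenyl)hept-4-en-3-one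
Conditions: LiCl, DBU, MeCN, 0 °C → rt
Reagents that add atoms: none
Why: Horner–Wadsworth–Emmons olefination under LiCl/amine (Masamune–Roush) conditions, in which the lithium-chelated β-keto phosphonate is acidic enough for DBU so that the enolisable aldehyde is spared aldol self-condensation, and the stabilised carbanion should give the E-enone.

Step 2
Reactants: 3 (E)-7-(2-methoxyphenyl)hept-4-en-3-one; 4 1-(tert-butyldimethylsilyloxy)-1-methoxyethene
Product: 6 methyl 3-[2-(2-methoxyphenyl)ethyl]-5-oxoheptanoate (racemic), via silyl enol ether adduct 5 (not isolated)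
Conditions: Sc(OTf)3 (5 mol%), CH2Cl2, −78 → −20 °C; then 1 M HCl, THF, rt
Reagents that add atoms: none
Why: Mukaiyama–Michael addition, in which the Lewis acid activates the enone, the unhindered acetate ketene silyl acetal attacks the β-carbon (the future C6) and silicon ends on the enolate oxygen to give 5, which dilute acid hydrolyses to the δ-keto ester; C6 is formed racemic, which is irrelevant because it becomes an arene carbon.

Step 3
Reactants: 6 methyl 3-[2-(2-methoxyphenyl)ethyl]-5-oxoheptanoate
Product: 7 methyl 4-(2-ethyl-1,3-dioxolan-2-yl)-3-[2-(2-methoxyphenyl)ethyl]butanoate (racemic)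
Conditions: HOCH2CH2OH, p-TsOH·H2O (cat.), toluene, reflux, Dean–Stark
Reagents that add atoms: ethylene glycol, OCCO
Why: Acid-catalysed ketalisation driven by azeotropic removal of water, which takes the ketone α-protons (more acidic than the ester α-protons) out of play before the strong-base step, while the methyl ester and aryl ether are inert.

Step 4
Reactants: 7 methyl 4-(2-ethyl-1,3-dioxolan-2-yl)-3-[2-(2-methoxyphenyl)ethyl]butanoate (two molecules)
Product: 9 dimethyl 2,3-bis[1-(2-ethyl-1,3-dioxolan-2-yl)-4-(2-methoxyphenyl)butan-2-yl]succinate (diastereomer mixture), via lithium ester enolate 8 (not isolated)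
Conditions: LiN(iPr)2 (LDA, commercial solution, 1.1 equiv), THF, −78 °C; then anhydrous CuBr2 (1.1 equiv), −78 °C → rt
Reagents that add atoms: none
Why: Oxidative homocoupling of a lithium ester enolate with divalent copper, a known route to 2,3-disubstituted succinates, in which one-electron oxidation of 8 gives an α-ester radical (or the α-bromo ester) that joins a second enolate unit to form C5–C5' between two sp3 carbons; C5 and C5' arise without control, and all diastereomers are carried on because the four centres are erased in step 7.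

Step 5
Reactants: 9 dimethyl 2,3-bis[1-(2-ethyl-1,3-dioxolan-2-yl)-4-(2-methoxyphenyl)butan-2-yl]succinate
Product: 10 dimethyl 2,3-bis[1-(2-methoxyphenyl)-5-oxoheptan-3-yl]succinate (diastereomer mixture)
Conditions: 1 M HCl, THF, rt
Reagents that add atoms: water, O
Why: Acid hydrolysis of the two dioxolanes through oxocarbenium ions, mild enough at room temperature to leave the hindered methyl esters and the aryl ethers untouched, frees both ethyl ketones.

Step 6
Reactants: 10 dimethyl 2,3-bis[1-(2-methoxyphenyl)-5-oxoheptan-3-yl]succinate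
Product: 13 4,4'-bi[2-methyl-5-[2-(2-methoxyphenyl)ethyl]cyclohexane-1,3-dione] (diastereomer mixture), via monocyclised dione ester 11 (not isolated), via disodium bis-diketonate 12 (not isolated)
Conditions: NaOMe (6 equiv), MeOH–toluene (about 0.03 M), reflux; then cold 1 M HCl to pH 3
Reagents that add atoms: none
Why: Methoxide enolises each ethyl ketone reversibly, the C3 enolate carbon adds to the adjacent succinate ester carbonyl C4, methoxide leaves, and the new β-diketone is deprotonated at once to its diketonate (first in 11, then 12), which pulls both acylations forward. This is the Dieckmann-type intramolecular Claisen acylation by which 5-oxoalkanoates such as methyl 5-oxoheptanoate are converted to 2-methylcyclohexane-1,3-dione. Ring A (bond C3–C4) and ring B (bond C3'–C4') each close in the 6-(enolendo)-exo-trig mode. The only new sp3 centres, C3 and C3', are planar in the diketonate and labile in 13, so nothing has to control them, and C5, C5', C6 and C6' are carried as a mixture because all become arene carbons in step 7. The selectivity needed is among enolates: the C1 enolate cannot reach its own ester (four-membered ring) but can reach the remote ester C4' by a 5-(enolexo)-exo-trig closure to a 2-propanoylcyclopentanone, and the C5' ester enolate can add to C2 in a five-ring aldol that can neither dehydrate by E1cB nor complete a Stobbe sequence, since the attacking carbon becomes quaternary. Methyl esters matched with NaOMe in hot methanol keep these side paths reversible through retro-Claisen and retro-aldol steps, so material should collect in the anion of the cyclohexane-1,3-dione, a vinylogous acid several pKa units stronger than the acylcyclopentanone, and its solubility in aqueous NaHCO3 allows separation from weaker acids.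

Step 7
Reactants: 13 4,4'-bi[2-methyl-5-[2-(2-methoxyphenyl)ethyl]cyclohexane-1,3-dione]
Product: 14 6,6'-bis[2-(2-methoxyphenyl)ethyl]-3,3'-dimethyl-[1,1'-biphenyl]-2,2',4,4'-tetrol (racemic axis)
Conditions: 10% Pd/C (10 mol% Pd), K2CO3 (20 mol%), ethylene (1 atm, closed vessel), DMA, 150 °C, air excluded
Reagents that add atoms: none
Why: Heterogeneous transfer dehydrogenation of cyclohexane-1,3-diones to resorcinols, in which the enol form binds to the zerovalent palladium surface, one H2 equivalent (C5–H and C6–H) per ring is passed to ethylene and tautomerisation gives the arene, while the olefin acceptor permits a lower temperature than acceptor-free dehydrogenation and the trace of carbonate neutralises acid in the catalyst, both of which disfavour furan formation; all four sp3 centres vanish and the hindered axis forms as a racemate.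

Step 8
Reactants: 14 6,6'-bis[2-(2-methoxyphenyl)ethyl]-3,3'-dimethyl-[1,1'-biphenyl]-2,2',4,4'-tetrol
Product: 15 4,4'-dihydroxy-2,2'-bis[2-(2-methoxyphenyl)ethyl]-5,5'-dimethyl-[1,1'-bi(cyclohexa-1,4-diene)]-3,3',6,6'-tetrone (target, CNP0293637.0)
Conditions: (KSO3)2NO (5 equiv), aq. KH2PO4 buffer, acetone–H2O, 0 °C → rt
Reagents that add atoms: potassium nitrosodisulfonate (KSO3)2NO, [K+].[K+].[O-]S(=O)(=O)N([O])S(=O)(=O)[O-]
Why: Teuber oxidation, in which one nitroxyl radical abstracts a phenolic hydrogen and a second couples at C1, the only free ring position and para to the C4 hydroxyl, so that loss of imidodisulfonate gives the 1,4-quinone with the C2 hydroxyl retained (ortho attack from the C2 phenoxyl gives the same compound as its tautomer), while the anisole rings carry no free OH and stay untouched.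

Compound list
1 | 3-(2-methoxyphenyl)propanal | COc1ccccc1CCC=O | starting material
2 | diethyl (2-oxobutyl)phosphonate | CCOP(=O)(CC(=O)CC)OCC | starting material
3 | (E)-7-(2-methoxyphenyl)hept-4-en-3-one | CCC(=O)/C=C/CCc1ccccc1OC | intermediate
4 | 1-(tert-butyldimethylsilyloxy)-1-methoxyethene | COC(=C)O[Si](C)(C)C(C)(C)C | starting material
5 | methyl 5-[(tert-butyldimethylsilyl)oxy]-3-[2-(2-methoxyphenyl)ethyl]hept-4-enoate (racemic, E/Z mixture) | COC(=O)CC(CCc1ccccc1OC)C=C(CC)O[Si](C)(C)C(C)(C)C | intermediate
6 | methyl 3-[2-(2-methoxyphenyl)ethyl]-5-oxoheptanoate (racemic) | COC(=O)CC(CCc1ccccc1OC)CC(=O)CC | intermediate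
7 | methyl 4-(2-ethyl-1,3-dioxolan-2-yl)-3-[2-(2-methoxyphenyl)ethyl]butanoate (racemic) | COC(=O)CC(CCc1ccccc1OC)CC1(CC)OCCO1 | intermediate
8 | lithium enolate of 7 | [Li+].COC([O-])=CC(CCc1ccccc1OC)CC1(CC)OCCO1 | intermediate
9 | dimethyl 2,3-bis[1-(2-ethyl-1,3-dioxolan-2-yl)-4-(2-methoxyphenyl)butan-2-yl]succinate (diastereomer mixture) | COC(=O)C(C(CCc1ccccc1OC)CC1(CC)OCCO1)C(C(CCc1ccccc1OC)CC1(CC)OCCO1)C(=O)OC | intermediate
10 | dimethyl 2,3-bis[1-(2-methoxyphenyl)-5-oxoheptan-3-yl]succinate (diastereomer mixture) | COC(=O)C(C(CCc1ccccc1OC)CC(=O)CC)C(C(CCc1ccccc1OC)CC(=O)CC)C(=O)OC | intermediate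
11 | methyl 2-{6-[2-(2-methoxyphenyl)ethyl]-3-methyl-2,4-dioxocyclohexyl}-3-[2-(2-methoxyphenyl)ethyl]-5-oxoheptanoate (diastereomer mixture, present as its sodium diketonate) | O=C1C(C)C(=O)CC(CCc2ccccc2OC)C1C(C(=O)OC)C(CCc1ccccc1OC)CC(=O)CC | intermediate
12 | disodium bis-diketonate of 13 | [Na+].[Na+].[O-]C1=C(C)C(=O)CC(CCc2ccccc2OC)C1C1C(CCc2ccccc2OC)CC(=O)C(C)=C1[O-] | intermediate
13 | 4,4'-bi[2-methyl-5-[2-(2-methoxyphenyl)ethyl]cyclohexane-1,3-dione] (diastereomer and tautomer mixture) | O=C1C(C)C(=O)CC(CCc2ccccc2OC)C1C1C(CCc2ccccc2OC)CC(=O)C(C)C1=O | intermediate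
14 | 6,6'-bis[2-(2-methoxyphenyl)ethyl]-3,3'-dimethyl-[1,1'-biphenyl]-2,2',4,4'-tetrol (racemic axis) | Cc1c(O)cc(CCc2ccccc2OC)c(c1O)-c1c(CCc2ccccc2OC)cc(O)c(C)c1O | intermediate
15 | 4,4'-dihydroxy-2,2'-bis[2-(2-methoxyphenyl)ethyl]-5,5'-dimethyl-[1,1'-bi(cyclohexa-1,4-diene)]-3,3',6,6'-tetrone | COc1ccccc1CCC1=C(C2=C(CCc3ccccc3OC)C(=O)C(O)=C(C)C2=O)C(=O)C(C)=C(O)C1=O | target

Total step count: 8. Longest linear sequence: 8 (from 1 to 15).

Steps most likely to fail

Step 6. The second acylation must occur at an ester carbon buried between two branched carbons. The sequence may therefore stall after one ring closure. The C1 enolate may be diverted to the remote ester. The first diketonate oxygen may also be trapped by the remaining ester as an enol lactone. The fallback closes the ring first and makes the axis second; it sets out from 6 and comes back at 13. Keto ester 6, whose ester is unhindered and which has no remote ester, is cyclised alone with NaOMe in MeOH to 5-[2-(2-methoxyphenyl)ethyl]-2-methylcyclohexane-1,3-dione F1. MeOH with catalytic p-TsOH turns this into the vinylogous ester 3-methoxy-5-[2-(2-methoxyphenyl)ethyl]-2-methylcyclohex-2-en-1-one F2, a single constitutional isomer because the two carbonyl groups of F1 are equivalent. LiN(iPr)2 in THF at −78 °C removes the α' proton next to the branched carbon (the future C5). CuCl2 in THF/DMF then couples two ketone enolates oxidatively to 4,4'-dimethoxy-6,6'-bis[2-(2-methoxyphenyl)ethyl]-3,3'-dimethyl-[1,1'-bi(cyclohex-3-ene)]-2,2'-dione F3. Dilute HCl in THF at room temperature hydrolyses both enol ethers to 13.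

Step 4. Coupling of the β-branched enolate may be slow, so α-bromination by CuBr2, disproportionation of the radical or Claisen self-condensation may take over. The fallback never joins two hindered carbons directly; it sets out from 7 and comes back at 10. Enolate 8 is alkylated with the unhindered electrophile methyl bromoacetate to give dimethyl 2-[1-(2-ethyl-1,3-dioxolan-2-yl)-4-(2-methoxyphenyl)butan-2-yl]succinate F4. LiN(iPr)2 and TBSCl enolise and silylate the less hindered CH2 ester to methyl 4-[(tert-butyldimethylsilyl)oxy]-2-[1-(2-ethyl-1,3-dioxolan-2-yl)-4-(2-methoxyphenyl)butan-2-yl]-4-methoxybut-3-enoate F5. A second Mukaiyama–Michael addition of F5 to enone 3, catalysed by Sc(OTf)3, forms C5'–C6'. It gives dimethyl 2-[5-[(tert-butyldimethylsilyl)oxy]-1-(2-methoxyphenyl)hept-4-en-3-yl]-3-[1-(2-ethyl-1,3-dioxolan-2-yl)-4-(2-methoxyphenyl)butan-2-yl]succinate F6. 1 M HCl in THF cleaves the silyl enol ether and the remaining dioxolane to 10, so premature loss of the ketal under the Lewis acid does no harm.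

Step 7. The crowded rings may bind poorly to the metal surface, which would leave partly dehydrogenated material. Prolonged heating may also cyclodehydrate the C4–C5–C5'–C4' 1,4-dicarbonyl array to a furan, which would then aromatise to a dibenzofuran. The fallback replaces surface catalysis and heat by hydride abstraction from an activated derivative; it sets out from 13 and comes back at 14. TMSOTf and Et3N in CH2Cl2 convert 13 into 6,6'-bis[2-(2-methoxyphenyl)ethyl]-3,3'-dimethyl-2,2',4,4'-tetrakis(trimethylsilyloxy)-1,1',6,6'-tetrahydro-1,1'-biphenyl F7, which also masks the 1,4-dicarbonyl unit. DDQ (2 equiv) buffered with 2,4,6-collidine at 0 °C dehydrogenates the electron-rich dienes far faster than it attacks the benzylic positions. The product is 6,6'-bis[2-(2-methoxyphenyl)ethyl]-3,3'-dimethyl-2,2',4,4'-tetrakis(trimethylsilyloxy)-1,1'-biphenyl F8. Dilute HCl in aqueous THF removes the silyl groups to give 14.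

Further compounds
F1 | step 6 | 5-[2-(2-methoxyphenyl)ethyl]-2-methylcyclohexane-1,3-dione | CC1C(=O)CC(CCc2ccccc2OC)CC1=O
F2 | step 6 | 3-methoxy-5-[2-(2-methoxyphenyl)ethyl]-2-methylcyclohex-2-en-1-one (racemic) | COC1=C(C)C(=O)CC(CCc2ccccc2OC)C1
F3 | step 6 | 4,4'-dimethoxy-6,6'-bis[2-(2-methoxyphenyl)ethyl]-3,3'-dimethyl-[1,1'-bi(cyclohex-3-ene)]-2,2'-dione (diastereomer mixture) | COC1=C(C)C(=O)C(C(CCc2ccccc2OC)C1)C1C(CCc2ccccc2OC)CC(OC)=C(C)C1=O
F4 | step 4 | dimethyl 2-[1-(2-ethyl-1,3-dioxolan-2-yl)-4-(2-methoxyphenyl)butan-2-yl]succinate (diastereomer mixture) | COC(=O)CC(C(=O)OC)C(CCc1ccccc1OC)CC1(CC)OCCO1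
F5 | step 4 | methyl 4-[(tert-butyldimethylsilyl)oxy]-2-[1-(2-ethyl-1,3-dioxolan-2-yl)-4-(2-methoxyphenyl)butan-2-yl]-4-methoxybut-3-enoate | COC(=CC(C(=O)OC)C(CCc1ccccc1OC)CC1(CC)OCCO1)O[Si](C)(C)C(C)(C)C
F6 | step 4 | dimethyl 2-[5-[(tert-butyldimethylsilyl)oxy]-1-(2-methoxyphenyl)hept-4-en-3-yl]-3-[1-(2-ethyl-1,3-dioxolan-2-yl)-4-(2-methoxyphenyl)butan-2-yl]succinate (diastereomer mixture) | COC(=O)C(C(CCc1ccccc1OC)C=C(CC)O[Si](C)(C)C(C)(C)C)C(C(=O)OC)C(CCc1ccccc1OC)CC1(CC)OCCO1
F7 | step 7 | 6,6'-bis[2-(2-methoxyphenyl)ethyl]-3,3'-dimethyl-2,2',4,4'-tetrakis(trimethylsilyloxy)-1,1',6,6'-tetrahydro-1,1'-biphenyl (diastereomer mixture) | CC1=C(O[Si](C)(C)C)C(C(CCc2ccccc2OC)C=C1O[Si](C)(C)C)C1C(CCc2ccccc2OC)C=C(O[Si](C)(C)C)C(C)=C1O[Si](C)(C)C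
F8 | step 7 | 6,6'-bis[2-(2-methoxyphenyl)ethyl]-3,3'-dimethyl-2,2',4,4'-tetrakis(trimethylsilyloxy)-1,1'-biphenyl | Cc1c(O[Si](C)(C)C)cc(CCc2ccccc2OC)c(c1O[Si](C)(C)C)-c1c(CCc2ccccc2OC)cc(O[Si](C)(C)C)c(C)c1O[Si](C)(C)C
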